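With the oxepene numbered O1, C2 (quaternary), C3, C4, C5=C6, C7, the plan treats C6 of the allylic ether C5=C6–C7–O1 as a carbene carbon added across the enol ether double bond of a dihydropyran and then inserted between C5 and C7. One AgOAc-assisted electrocyclic opening of the dibromocyclopropane enlarges the pyran to the seven-membered ring, fixes the alkene at C5=C6, and leaves bromine on C6 for a B-alkyl Suzuki coupling and an acetal at C7 for later reduction. The precursor is a 7,7-dibromo-2-oxabicyclo[4.1.0]heptane whose quaternary carbon (future C2, S) already carries the 2-(trimethylsilyl)ethyl ester and the N-methoxy-N-methylacetamide arm, set by a Cu(OTf)2–bis(oxazoline) aldol.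

Key step: step 8

Remark: 16 and 18 are each carried forward as the pair of diastereomers that differ only at centres destroyed in steps 8 and 9; one isomer of each is drawn.

**Route**

Step 1
Reactants: 1 oxalyl chloride; 2 2-(trimethylsilyl)ethanol (two equivalents)
Product: 3 bis[2-(trimethylsilyl)ethyl] oxalate
Conditions: 2 (2.1 equiv), pyridine (2.2 equiv), CH2Cl2, 0 °C → rt
Reagents that add atoms: 2-(trimethylsilyl)ethanol (second equivalent), C[Si](C)(C)CCO
Why: Each acid chloride function of oxalyl chloride acylates one molecule of the primary alcohol (nucleophilic acyl substitution), which installs from the outset the fluoride-labile ester that the end game needs.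

Step 2
Reactants: 4 4-chlorobutanal dimethyl acetal; 3 bis[2-(trimethylsilyl)ethyl] oxalate
Product: 6 2-(trimethylsilyl)ethyl 6,6-dimethoxy-2-oxohexanoate, via Grignard reagent 5 (not isolated)
Conditions: Mg, I2 (cat.), THF, reflux; then added to 3 (2 equiv), THF, −78 °C; aq. NH4Cl
Reagents that add atoms: none
Why: Inverse addition of a Grignard reagent to excess dialkyl oxalate at low temperature stops at the α-keto ester because the tetrahedral adduct only collapses on quench, and the acetal is inert to the organomagnesium.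

Step 3
Reactants: 7 S-tert-butyl thioacetate
Product: 8 1-(tert-butylsulfanyl)-1-(trimethylsilyloxy)ethene
Conditions: LiN(i-Pr)2, THF, −78 °C; Me3SiCl, −78 °C → rt; distillation
Reagents that add atoms: chlorotrimethylsilane, C[Si](C)(C)Cl
Why: Kinetic enolisation of the thioester and O-silylation of the lithium enolate give the silyl ketene thioacetal needed for a Mukaiyama aldol.

Step 4
Reactants: 6 2-(trimethylsilyl)ethyl 6,6-dimethoxy-2-oxohexanoate; 8 1-(tert-butylsulfanyl)-1-(trimethylsilyloxy)ethene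
Product: 10 2-(trimethylsilyl)ethyl (2S)-2-[2-(tert-butylsulfanyl)-2-oxoethyl]-2-hydroxy-6,6-dimethoxyhexanoate, via trimethylsilyl ether 9 (not isolated)
Conditions: Cu(OTf)2 (10 mol%), (S,S)-t-Bu-box [2,2'-(propane-2,2-diyl)bis((4S)-4-tert-butyl-4,5-dihydrooxazole)] (11 mol%), THF, −78 °C; then PPTS (cat.), MeOH, 0 °C
Reagents that add atoms: none
Why: In this catalytic enantioselective Mukaiyama aldol the keto ester chelates divalent copper in a square-planar complex whose tert-butyl groups shield the re face of the ketone, so the enolsilane should add to the si face and set C2 as S (OH > CO2R > CH2COS > chain), after which brief methanolysis removes the silyl group from 9 without disturbing the dimethyl acetal.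

Step 5
Reactants: 10 2-(trimethylsilyl)ethyl (2S)-2-[2-(tert-butylsulfanyl)-2-oxoethyl]-2-hydroxy-6,6-dimethoxyhexanoate
Product: 11 2-(trimethylsilyl)ethyl (2S)-2-hydroxy-6,6-dimethoxy-2-{2-[methoxy(methyl)amino]-2-oxoethyl}hexanoate
Conditions: MeNHOMe (free base, 3 equiv), AgOCOCF3 (1.2 equiv), THF, 0 °C → rt, dark
Reagents that add atoms: N,O-dimethylhydroxylamine, CNOC
Why: Monovalent silver binds sulfur and the α-effect amine displaces the thiolate (silver-assisted aminolysis of a thioester), which spares the hindered C2 ester and the acetal and gives the least acidic acyl derivative for the base and cation steps ahead.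

Step 6
Reactants: 11 2-(trimethylsilyl)ethyl (2S)-2-hydroxy-6,6-dimethoxy-2-{2-[methoxy(methyl)amino]-2-oxoethyl}hexanoate
Product: 13 2-(trimethylsilyl)ethyl (2S)-2-{2-[methoxy(methyl)amino]-2-oxoethyl}-3,4-dihydro-2H-pyran-2-carboxylate, via cyclic methyl acetal 12 (not isolated)
Conditions: PPTS (0.2 equiv), pyridine (0.2 equiv), PhCl, 130 °C, N2 sweep
Reagents that add atoms: none
Why: Acid-catalysed transacetalisation lets the tertiary hydroxyl close the six-membered cyclic acetal 12, and continued heating with the buffered acid expels the second methanol from the ring oxocarbenium ion by proton loss to give the enol ether, driven by removal of methanol.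

Step 7
Reactants: 13 2-(trimethylsilyl)ethyl (2S)-2-{2-[methoxy(methyl)amino]-2-oxoethyl}-3,4-dihydro-2H-pyran-2-carboxylate; 14 bromoform
Product: 16 2-(trimethylsilyl)ethyl (1S,3S,6R)-7,7-dibromo-3-{2-[methoxy(methyl)amino]-2-oxoethyl}-2-oxabicyclo[4.1.0]heptane-3-carboxylate, via dibromocarbene 15 (not isolated)
Conditions: CHBr3 (3 equiv), KOtBu (3 equiv, portionwise), pentane/Et2O, −20 → 0 °C; used crude and cold
Reagents that add atoms: none
Why: α-Elimination of bromoform gives dibromocarbene, which adds in a concerted [2+1] manner to the electron-rich enol ether, while the far more acidic bromoform consumes tert-butoxide before it can enolise the amide arm or touch the ester that lacks α-hydrogens.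

Step 8
Reactants: 16 2-(trimethylsilyl)ethyl (1S,3S,6R)-7,7-dibromo-3-{2-[methoxy(methyl)amino]-2-oxoethyl}-2-oxabicyclo[4.1.0]heptane-3-carboxylate
Product: 18 2-(trimethylsilyl)ethyl (2S,7R)-6-bromo-7-methoxy-2-{2-[methoxy(methyl)amino]-2-oxoethyl}-2,3,4,7-tetrahydrooxepine-2-carboxylate, via oxocarbenium ion 17 (not isolated)
Conditions: AgOAc (2.5 equiv), MeOH, rt → 40 °C, dark
Reagents that add atoms: methanol, CO
Why: Monovalent silver abstracts the bromide lying over the six-membered ring while the ring-fusion bond (C5–C7 in oxepene numbering) opens in a disrotatory two-electron electrocyclic process to the 2-bromoallyl cation 17, which is an oxocarbenium ion through O1 and is captured by methanol at C7; the closest known reaction is the silver- or base-promoted expansion of gem-dibromocyclopropanes fused to glycal-type dihydropyrans. The oxepene is not formed by cyclisation but by enlargement of the existing pyran when the shared cyclopropane bond breaks, so no entropic price for seven-ring closure is paid and cyclopropane strain supplies the driving force. Orbital symmetry makes the ring carbons, which are cis to the departing bromide, rotate inward, so only the endo bromide can leave and the allyl cation is the all-cis one that a seven-membered ring can hold; each diastereomer of 16 has such a bromide. The step needs capture at C7 and not at C5, which the concentration of positive charge on the oxygen-bearing carbon secures, and it needs solvent capture to outrun the C2 ester and amide carbonyl groups, which methanol as solvent and the acetic acid/acetate buffer formed from AgOAc secure. The new C7 centre is uncontrolled and irrelevant because step 9 removes it, and C2 is a spectator because none of its bonds takes part.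

Step 9
Reactants: 18 2-(trimethylsilyl)ethyl (2S,7R)-6-bromo-7-methoxy-2-{2-[methoxy(methyl)amino]-2-oxoethyl}-2,3,4,7-tetrahydrooxepine-2-carboxylate
Product: 20 2-(trimethylsilyl)ethyl (2S)-6-bromo-2-{2-[methoxy(methyl)amino]-2-oxoethyl}-2,3,4,7-tetrahydrooxepine-2-carboxylate, via oxocarbenium methoxytrifluoroborate 19 (not isolated)
Conditions: Et3SiH (5 equiv), BF3·OEt2 (2 equiv), CH2Cl2, −78 → −20 °C
Reagents that add atoms: none
Why: BF3 takes the C7 methoxy group and leaves the ring oxocarbenium ion as its methoxytrifluoroborate 19, to which triethylsilane delivers hydride at C7, the carbon that carries most of the positive charge (ionic hydrogenation, as in the reductive deoxygenation of glycosides), and doing this before the side chain is attached means that no remote alkene can trap the cation.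

Step 10
Reactants: 21 acrolein; 22 ethyl 2-(triphenylphosphoranylidene)propanoate
Product: 23 ethyl (2E)-2-methylpenta-2,4-dienoate
Conditions: CH2Cl2, 0 °C → rt
Reagents that add atoms: none
Why: Wittig olefination with a stabilised α-methyl ylide reacts only at the aldehyde and should give the E trisubstituted enoate through the thermodynamically preferred oxaphosphetane.

Step 11
Reactants: 23 ethyl (2E)-2-methylpenta-2,4-dienoate
Product: 24 (2E)-2-methylpenta-2,4-dien-1-ol
Conditions: i-Bu2AlH (2.2 equiv), CH2Cl2, −78 °C; aq. potassium sodium tartrate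
Reagents that add atoms: none
Why: Two 1,2-hydride deliveries from the aluminium hydride reduce the conjugated ester to the allylic alcohol without touching the diene or its geometry.

Step 12
Reactants: 24 (2E)-2-methylpenta-2,4-dien-1-ol
Product: 25 triethyl{[(2E)-2-methylpenta-2,4-dien-1-yl]oxy}silane
Conditions: Et3SiCl, imidazole, CH2Cl2, 0 °C
Reagents that add atoms: chlorotriethylsilane, CC[Si](Cl)(CC)CC
Why: Silylation of a primary alcohol gives an ether that tolerates the borane and aqueous carbonate yet is removed later by mild acidic methanolysis.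

Step 13
Reactants: 25 triethyl{[(2E)-2-methylpenta-2,4-dien-1-yl]oxy}silane; 20 2-(trimethylsilyl)ethyl (2S)-6-bromo-2-{2-[methoxy(methyl)amino]-2-oxoethyl}-2,3,4,7-tetrahydrooxepine-2-carboxylate
Product: 27 2-(trimethylsilyl)ethyl (2S)-2-{2-[methoxy(methyl)amino]-2-oxoethyl}-6-[(3E)-4-methyl-5-(triethylsilyloxy)pent-3-en-1-yl]-2,3,4,7-tetrahydrooxepine-2-carboxylate, via alkylborane 26 (not isolated)
Conditions: 9-BBN-H (1.1 equiv), THF, 0 °C → rt; then 20, PdCl2(dppf) (5 mol%), AsPh3 (10 mol%), Cs2CO3 (3 equiv), DMF/THF/H2O, rt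
Reagents that add atoms: none
Why: In this B-alkyl Suzuki–Miyaura coupling 9-BBN adds anti-Markovnikov to the only monosubstituted alkene of the diene (the trisubstituted one is too hindered) and the base-activated borane 26 transfers its primary alkyl group to the vinylpalladium species from the C6 bromide with retention of both alkene geometries.

Step 14
Reactants: 28 hydroquinone
Product: 29 1,4-bis(methoxymethoxy)benzene
Conditions: NaH (2.4 equiv), MOMCl (2.4 equiv), DMF, 0 °C → rt
Reagents that add atoms: chloromethyl methyl ether, COCCl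
Why: Williamson-type O-alkylation of both phenoxides gives acetal ethers that later direct ortho-lithiation and withstand organolithium and fluoride.

Step 15
Reactants: 29 1,4-bis(methoxymethoxy)benzene; 27 2-(trimethylsilyl)ethyl (2S)-2-{2-[methoxy(methyl)amino]-2-oxoethyl}-6-[(3E)-4-methyl-5-(triethylsilyloxy)pent-3-en-1-yl]-2,3,4,7-tetrahydrooxepine-2-carboxylate
Product: 32 2-(trimethylsilyl)ethyl (2S)-2-{2-[2,5-bis(methoxymethoxy)phenyl]-2-oxoethyl}-6-[(3E)-5-hydroxy-4-methylpent-3-en-1-yl]-2,3,4,7-tetrahydrooxepine-2-carboxylate, via aryllithium 30 (not isolated), via silyl ether ketone 31 (not isolated)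
Conditions: 29 (1.6 equiv), n-BuLi (1.5 equiv), THF, 0 °C; then 27, −78 °C; aq. NH4Cl; crude with PPTS (cat.), MeOH, rt
Reagents that add atoms: none
Why: Directed ortho-metalation gives 30, which should add once to the N-methoxy-N-methylamide (Weinreb ketone synthesis) in preference to the neopentyl-type C2 ester, and mild acidic methanolysis then removes only the triethylsilyl ether.

Step 16
Reactants: 33 (E)-4-hydroxycinnamic acid (p-coumaric acid)
Product: 35 (2E)-3-[4-(tert-butyldimethylsilyloxy)phenyl]prop-2-enoic acid, via bis-silyl derivative 34 (not isolated)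
Conditions: TBSCl (2.3 equiv), imidazole, DMF, rt; then AcOH/THF/H2O, rt
Reagents that add atoms: tert-butyl(chloro)dimethylsilane, CC(C)(C)[Si](C)(C)Cl
Why: Both acidic oxygens are silylated and the much more labile silyl ester is then hydrolysed selectively, leaving the phenol masked and the acid free.

Step 17
Reactants: 32 2-(trimethylsilyl)ethyl (2S)-2-{2-[2,5-bis(methoxymethoxy)phenyl]-2-oxoethyl}-6-[(3E)-5-hydroxy-4-methylpent-3-en-1-yl]-2,3,4,7-tetrahydrooxepine-2-carboxylate; 35 (2E)-3-[4-(tert-butyldimethylsilyloxy)phenyl]prop-2-enoic acid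
Product: 36 2-(trimethylsilyl)ethyl (2S)-2-{2-[2,5-bis(methoxymethoxy)phenyl]-2-oxoethyl}-6-[(3E)-5-{[(2E)-3-(4-(tert-butyldimethylsilyloxy)phenyl)prop-2-enoyl]oxy}-4-methylpent-3-en-1-yl]-2,3,4,7-tetrahydrooxepine-2-carboxylate
Conditions: EDC·HCl, DMAP (cat.), CH2Cl2, 0 °C → rt
Reagents that add atoms: none
Why: Steglich-type carbodiimide esterification acylates the only free hydroxyl, a primary allylic alcohol, under neutral conditions that avoid allylic transposition.

Step 18
Reactants: 36 the fully protected coumarate ester (silylethyl ester, aryl silyl ether, two methoxymethyl ethers)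
Product: 37 (2S)-2-{2-[2,5-bis(methoxymethoxy)phenyl]-2-oxoethyl}-6-[(3E)-5-{[(2E)-3-(4-hydroxyphenyl)prop-2-enoyl]oxy}-4-methylpent-3-en-1-yl]-2,3,4,7-tetrahydrooxepine-2-carboxylic acid
Conditions: TASF [tris(dimethylamino)sulfonium difluorotrimethylsilicate] (4 equiv), DMF, 0 °C → rt, argon; dil. HCl to pH 3
Reagents that add atoms: none
Why: Fluoride attacks silicon, so the 2-(trimethylsilyl)ethyl ester fragments to the carboxylate, ethylene and Me3SiF and the aryl silyl ether is cleaved, while the weakly basic fluoride source should spare the coumarate and the β-alkoxy ketone and the hydroquinone stays masked.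

Step 19
Reactants: 37 the bis(methoxymethyl) ether acid
Product: 38 (2S)-2-[2-(2,5-dihydroxyphenyl)-2-oxoethyl]-6-[(3E)-5-{[(2E)-3-(4-hydroxyphenyl)prop-2-enoyl]oxy}-4-methylpent-3-en-1-yl]-2,3,4,7-tetrahydrooxepine-2-carboxylic acid
Conditions: HCl (2 M) in i-PrOH/THF/H2O, 40 °C, argon
Reagents that add atoms: none
Why: Acid-catalysed hydrolysis of the two aryl methoxymethyl acetals (the one ortho to the ketone first) is run under conditions meant to be too mild to ionise the allylic ester or protonate the trisubstituted alkenes, and the hydroquinone is liberated only in acid, where it is not air-oxidised.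

**Compound list**

1 | oxalyl chloride | O=C(Cl)C(=O)Cl | starting material
2 | 2-(trimethylsilyl)ethanol | C[Si](C)(C)CCO | starting material
3 | bis[2-(trimethylsilyl)ethyl] oxalate | C[Si](C)(C)CCOC(=O)C(=O)OCC[Si](C)(C)C | intermediate
4 | 4-chlorobutanal dimethyl acetal | COC(OC)CCCCl | starting material
5 | (4,4-dimethoxybutyl)magnesium chloride | COC(OC)CCC[Mg]Cl | intermediate
6 | 2-(trimethylsilyl)ethyl 6,6-dimethoxy-2-oxohexanoate | C[Si](C)(C)CCOC(=O)C(=O)CCCC(OC)OC | intermediate
7 | S-tert-butyl thioacetate | CC(=O)SC(C)(C)C | starting material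
8 | 1-(tert-butylsulfanyl)-1-(trimethylsilyloxy)ethene | C=C(O[Si](C)(C)C)SC(C)(C)C | intermediate
9 | 2-(trimethylsilyl)ethyl (2S)-2-[2-(tert-butylsulfanyl)-2-oxoethyl]-6,6-dimethoxy-2-(trimethylsilyloxy)hexanoate | C[Si](C)(C)CCOC(=O)[C@@](O[Si](C)(C)C)(CC(=O)SC(C)(C)C)CCCC(OC)OC | intermediate
10 | 2-(trimethylsilyl)ethyl (2S)-2-[2-(tert-butylsulfanyl)-2-oxoethyl]-2-hydroxy-6,6-dimethoxyhexanoate | C[Si](C)(C)CCOC(=O)[C@@](O)(CC(=O)SC(C)(C)C)CCCC(OC)OC | intermediate
11 | 2-(trimethylsilyl)ethyl (2S)-2-hydroxy-6,6-dimethoxy-2-{2-[methoxy(methyl)amino]-2-oxoethyl}hexanoate | C[Si](C)(C)CCOC(=O)[C@@](O)(CC(=O)N(C)OC)CCCC(OC)OC | intermediate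
12 | 2-(trimethylsilyl)ethyl (2S)-6-methoxy-2-{2-[methoxy(methyl)amino]-2-oxoethyl}tetrahydro-2H-pyran-2-carboxylate (both C6 epimers) | C[Si](C)(C)CCOC(=O)[C@@]1(CC(=O)N(C)OC)CCCC(OC)O1 | intermediate
13 | 2-(trimethylsilyl)ethyl (2S)-2-{2-[methoxy(methyl)amino]-2-oxoethyl}-3,4-dihydro-2H-pyran-2-carboxylate | C[Si](C)(C)CCOC(=O)[C@@]1(CC(=O)N(C)OC)CCC=CO1 | intermediate
14 | bromoform | BrC(Br)Br | starting material
15 | dibromocarbene | Br[C]Br | intermediate
16 | 2-(trimethylsilyl)ethyl (1S,3S,6R)-7,7-dibromo-3-{2-[methoxy(methyl)amino]-2-oxoethyl}-2-oxabicyclo[4.1.0]heptane-3-carboxylate (cis-fused; formed together with the (1R,3S,6S) isomer, which serves equally) | C[Si](C)(C)CCOC(=O)[C@@]1(CC(=O)N(C)OC)CC[C@@H]2[C@H](O1)C2(Br)Br | intermediate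
17 | (2S)-6-bromo-2-{2-[methoxy(methyl)amino]-2-oxoethyl}-2-{[2-(trimethylsilyl)ethoxy]carbonyl}-3,4-dihydro-2H-oxepin-1-ium (cyclic 2-bromoallyl oxocarbenium ion) | C[Si](C)(C)CCOC(=O)[C@@]1(CC(=O)N(C)OC)CCC=C(Br)C=[O+]1 | intermediate
18 | 2-(trimethylsilyl)ethyl (2S,7R)-6-bromo-7-methoxy-2-{2-[methoxy(methyl)amino]-2-oxoethyl}-2,3,4,7-tetrahydrooxepine-2-carboxylate (formed together with the 7S epimer, which serves equally) | C[Si](C)(C)CCOC(=O)[C@@]1(CC(=O)N(C)OC)CCC=C(Br)[C@H](OC)O1 | intermediate
19 | (2S)-6-bromo-2-{2-[methoxy(methyl)amino]-2-oxoethyl}-2-{[2-(trimethylsilyl)ethoxy]carbonyl}-3,4-dihydro-2H-oxepin-1-ium methoxytrifluoroborate (ion pair formed from 18 and BF3) | C[Si](C)(C)CCOC(=O)[C@@]1(CC(=O)N(C)OC)CCC=C(Br)C=[O+]1.CO[B-](F)(F)F | intermediate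
20 | 2-(trimethylsilyl)ethyl (2S)-6-bromo-2-{2-[methoxy(methyl)amino]-2-oxoethyl}-2,3,4,7-tetrahydrooxepine-2-carboxylate | C[Si](C)(C)CCOC(=O)[C@@]1(CC(=O)N(C)OC)CCC=C(Br)CO1 | intermediate
21 | acrolein | C=CC=O | starting material
22 | ethyl 2-(triphenylphosphoranylidene)propanoate | CCOC(=O)C(C)=P(c1ccccc1)(c1ccccc1)c1ccccc1 | starting material
23 | ethyl (2E)-2-methylpenta-2,4-dienoate | C=C/C=C(\C)C(=O)OCC | intermediate
24 | (2E)-2-methylpenta-2,4-dien-1-ol | C=C/C=C(\C)CO | intermediate
25 | triethyl{[(2E)-2-methylpenta-2,4-dien-1-yl]oxy}silane | C=C/C=C(\C)CO[Si](CC)(CC)CC | intermediate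
26 | 9-[(3E)-4-methyl-5-(triethylsilyloxy)pent-3-en-1-yl]-9-borabicyclo[3.3.1]nonane | CC[Si](CC)(CC)OC/C(C)=C/CCB1C2CCCC1CCC2 | intermediate
27 | 2-(trimethylsilyl)ethyl (2S)-2-{2-[methoxy(methyl)amino]-2-oxoethyl}-6-[(3E)-4-methyl-5-(triethylsilyloxy)pent-3-en-1-yl]-2,3,4,7-tetrahydrooxepine-2-carboxylate | C[Si](C)(C)CCOC(=O)[C@@]1(CC(=O)N(C)OC)CCC=C(CC/C=C(\C)CO[Si](CC)(CC)CC)CO1 | intermediate
28 | hydroquinone | Oc1ccc(O)cc1 | starting material
29 | 1,4-bis(methoxymethoxy)benzene | COCOc1ccc(OCOC)cc1 | intermediate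
30 | [2,5-bis(methoxymethoxy)phenyl]lithium | [Li]c1cc(OCOC)ccc1OCOC | intermediate
31 | 2-(trimethylsilyl)ethyl (2S)-2-{2-[2,5-bis(methoxymethoxy)phenyl]-2-oxoethyl}-6-[(3E)-4-methyl-5-(triethylsilyloxy)pent-3-en-1-yl]-2,3,4,7-tetrahydrooxepine-2-carboxylate | C[Si](C)(C)CCOC(=O)[C@@]1(CC(=O)c2cc(OCOC)ccc2OCOC)CCC=C(CC/C=C(\C)CO[Si](CC)(CC)CC)CO1 | intermediate
32 | 2-(trimethylsilyl)ethyl (2S)-2-{2-[2,5-bis(methoxymethoxy)phenyl]-2-oxoethyl}-6-[(3E)-5-hydroxy-4-methylpent-3-en-1-yl]-2,3,4,7-tetrahydrooxepine-2-carboxylate | C[Si](C)(C)CCOC(=O)[C@@]1(CC(=O)c2cc(OCOC)ccc2OCOC)CCC=C(CC/C=C(\C)CO)CO1 | intermediate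
33 | (E)-4-hydroxycinnamic acid (p-coumaric acid) | OC(=O)/C=C/c1ccc(O)cc1 | starting material
34 | tert-butyldimethylsilyl (2E)-3-[4-(tert-butyldimethylsilyloxy)phenyl]prop-2-enoate | CC(C)(C)[Si](C)(C)OC(=O)/C=C/c1ccc(O[Si](C)(C)C(C)(C)C)cc1 | intermediate
35 | (2E)-3-[4-(tert-butyldimethylsilyloxy)phenyl]prop-2-enoic acid | OC(=O)/C=C/c1ccc(O[Si](C)(C)C(C)(C)C)cc1 | intermediate
36 | 2-(trimethylsilyl)ethyl (2S)-2-{2-[2,5-bis(methoxymethoxy)phenyl]-2-oxoethyl}-6-[(3E)-5-{[(2E)-3-(4-(tert-butyldimethylsilyloxy)phenyl)prop-2-enoyl]oxy}-4-methylpent-3-en-1-yl]-2,3,4,7-tetrahydrooxepine-2-carboxylate | C[Si](C)(C)CCOC(=O)[C@@]1(CC(=O)c2cc(OCOC)ccc2OCOC)CCC=C(CC/C=C(\C)COC(=O)/C=C/c2ccc(O[Si](C)(C)C(C)(C)C)cc2)CO1 | intermediate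
37 | (2S)-2-{2-[2,5-bis(methoxymethoxy)phenyl]-2-oxoethyl}-6-[(3E)-5-{[(2E)-3-(4-hydroxyphenyl)prop-2-enoyl]oxy}-4-methylpent-3-en-1-yl]-2,3,4,7-tetrahydrooxepine-2-carboxylic acid | OC(=O)[C@@]1(CC(=O)c2cc(OCOC)ccc2OCOC)CCC=C(CC/C=C(\C)COC(=O)/C=C/c2ccc(O)cc2)CO1 | intermediate
38 | (2S)-2-[2-(2,5-dihydroxyphenyl)-2-oxoethyl]-6-[(3E)-5-{[(2E)-3-(4-hydroxyphenyl)prop-2-enoyl]oxy}-4-methylpent-3-en-1-yl]-2,3,4,7-tetrahydrooxepine-2-carboxylic acid | OC(=O)[C@@]1(CC(=O)c2cc(O)ccc2O)CCC=C(CC/C=C(\C)COC(=O)/C=C/c2ccc(O)cc2)CO1 | target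

**Step count**

Total: 19 steps. Longest linear sequence: 13 steps (1, 2, 4, 5, 6, 7, 8, 9, 13, 15, 17, 18, 19).

**Steps most likely to fail**

Step 8. The cation may be intercepted by the C2 ester or amide carbonyl oxygen instead of methanol, with fragmentation of the silylethyl ester to a bridged acylal. It may also lose a C4 proton to a bromodienol ether, or the labile cyclopropane may open before silver and methanol are present. Fallback: the oxepene is closed by ring-closing metathesis and the dibromocyclopropane is avoided; the sequence sets out from 3 and rejoins the route at 27. From 3, but-3-enylmagnesium bromide at −78 °C gives 2-(trimethylsilyl)ethyl 2-oxohex-5-enoate F1. The aldol of step 4 with 8 gives, through the trimethylsilyl ether F2, the (2S)-hydroxy thioester F3, and the conditions of step 5 convert it into the N-methoxy-N-methylamide F4. Separately, borane 26 is coupled (PdCl2(dppf), aqueous Cs2CO3) with 2-bromoprop-2-en-1-ol to the 2-substituted allylic alcohol F5, which Cl3CCN and DBU turn into the trichloroacetimidate F6. Acid-catalysed alkylation (TfOH cat., CH2Cl2/cyclohexane, 0 °C) of the tertiary hydroxyl of F4 with F6, chosen because base would provoke retro-aldol cleavage, gives the diene ether F7. Ring-closing metathesis of F7 with second-generation Grubbs catalyst forms C5=C6 and comes back to the route at 27.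

Step 15. The aryllithium may attack the C2 ester as well as the amide, or deprotonate the CH2 next to the amide, after which β-elimination of O1 would open the oxepene. Fallback: the ketone is made at the aldehyde oxidation level. From 27, Cp2Zr(H)Cl in THF reduces only the N-methoxy-N-methylamide and gives the aldehyde F8. Aryllithium 30 adds to it at −78 °C, far faster than to any ester, to give the benzylic alcohol F9 as a mixture of epimers. Dess–Martin periodinane oxidation returns to the route at 31, which is desilylated to 32 as in step 15.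

Step 19. The acid needed for the second methoxymethyl ether may also solvolyse the allylic coumarate, start cation–olefin reactions between the two trisubstituted alkenes, or stop at partial deprotection. Fallback: an all-silyl protecting scheme that ends with fluoride alone, setting out from 27 and arriving at 38. 2-Bromobenzene-1,4-diol is silylated (TBSCl, imidazole) to 2-bromo-1,4-bis(tert-butyldimethylsilyloxy)benzene F10. Bromine–lithium exchange (n-BuLi, THF, −78 °C, kept cold to prevent silyl migration from oxygen to carbon) gives the aryllithium F11, which is added to 27 to give the silyl-protected ketone F12. PPTS in methanol removes only the triethylsilyl ether to give the alcohol F13, and esterification with 35 as in step 17 gives the tetrasilylated ester F14. One treatment with TASF in DMF under argon cleaves the silylethyl ester and the three aryl silyl ethers and arrives at 38.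

**Further compounds**

F1 | step 8 | 2-(trimethylsilyl)ethyl 2-oxohex-5-enoate | C[Si](C)(C)CCOC(=O)C(=O)CCC=C
F2 | step 8 | 2-(trimethylsilyl)ethyl (2S)-2-[2-(tert-butylsulfanyl)-2-oxoethyl]-2-(trimethylsilyloxy)hex-5-enoate | C[Si](C)(C)CCOC(=O)[C@@](O[Si](C)(C)C)(CC(=O)SC(C)(C)C)CCC=C
F3 | step 8 | 2-(trimethylsilyl)ethyl (2S)-2-[2-(tert-butylsulfanyl)-2-oxoethyl]-2-hydroxyhex-5-enoate | C[Si](C)(C)CCOC(=O)[C@@](O)(CC(=O)SC(C)(C)C)CCC=C
F4 | step 8 | 2-(trimethylsilyl)ethyl (2S)-2-hydroxy-2-{2-[methoxy(methyl)amino]-2-oxoethyl}hex-5-enoate | C[Si](C)(C)CCOC(=O)[C@@](O)(CC(=O)N(C)OC)CCC=C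
F5 | step 8 | (5E)-6-methyl-2-methylidene-7-(triethylsilyloxy)hept-5-en-1-ol | C=C(CO)CC/C=C(\C)CO[Si](CC)(CC)CC
F6 | step 8 | (5E)-6-methyl-2-methylidene-7-(triethylsilyloxy)hept-5-en-1-yl 2,2,2-trichloroacetimidate | C=C(COC(=N)C(Cl)(Cl)Cl)CC/C=C(\C)CO[Si](CC)(CC)CC
F7 | step 8 | 2-(trimethylsilyl)ethyl (2S)-2-{2-[methoxy(methyl)amino]-2-oxoethyl}-2-{[(5E)-6-methyl-2-methylidene-7-(triethylsilyloxy)hept-5-en-1-yl]oxy}hex-5-enoate | C[Si](C)(C)CCOC(=O)[C@@](OCC(=C)CC/C=C(\C)CO[Si](CC)(CC)CC)(CC(=O)N(C)OC)CCC=C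
F8 | step 15 | 2-(trimethylsilyl)ethyl (2S)-6-[(3E)-4-methyl-5-(triethylsilyloxy)pent-3-en-1-yl]-2-(2-oxoethyl)-2,3,4,7-tetrahydrooxepine-2-carboxylate | C[Si](C)(C)CCOC(=O)[C@@]1(CC=O)CCC=C(CC/C=C(\C)CO[Si](CC)(CC)CC)CO1
F9 | step 15 | 2-(trimethylsilyl)ethyl (2S)-2-{2-[2,5-bis(methoxymethoxy)phenyl]-2-hydroxyethyl}-6-[(3E)-4-methyl-5-(triethylsilyloxy)pent-3-en-1-yl]-2,3,4,7-tetrahydrooxepine-2-carboxylate (both carbinol epimers) | C[Si](C)(C)CCOC(=O)[C@@]1(CC(O)c2cc(OCOC)ccc2OCOC)CCC=C(CC/C=C(\C)CO[Si](CC)(CC)CC)CO1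
F10 | step 19 | 2-bromo-1,4-bis(tert-butyldimethylsilyloxy)benzene | CC(C)(C)[Si](C)(C)Oc1ccc(O[Si](C)(C)C(C)(C)C)c(Br)c1
F11 | step 19 | [2,5-bis(tert-butyldimethylsilyloxy)phenyl]lithium | [Li]c1cc(O[Si](C)(C)C(C)(C)C)ccc1O[Si](C)(C)C(C)(C)C
F12 | step 19 | 2-(trimethylsilyl)ethyl (2S)-2-{2-[2,5-bis(tert-butyldimethylsilyloxy)phenyl]-2-oxoethyl}-6-[(3E)-4-methyl-5-(triethylsilyloxy)pent-3-en-1-yl]-2,3,4,7-tetrahydrooxepine-2-carboxylate | C[Si](C)(C)CCOC(=O)[C@@]1(CC(=O)c2cc(O[Si](C)(C)C(C)(C)C)ccc2O[Si](C)(C)C(C)(C)C)CCC=C(CC/C=C(\C)CO[Si](CC)(CC)CC)CO1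
F13 | step 19 | 2-(trimethylsilyl)ethyl (2S)-2-{2-[2,5-bis(tert-butyldimethylsilyloxy)phenyl]-2-oxoethyl}-6-[(3E)-5-hydroxy-4-methylpent-3-en-1-yl]-2,3,4,7-tetrahydrooxepine-2-carboxylate | C[Si](C)(C)CCOC(=O)[C@@]1(CC(=O)c2cc(O[Si](C)(C)C(C)(C)C)ccc2O[Si](C)(C)C(C)(C)C)CCC=C(CC/C=C(\C)CO)CO1
F14 | step 19 | 2-(trimethylsilyl)ethyl (2S)-2-{2-[2,5-bis(tert-butyldimethylsilyloxy)phenyl]-2-oxoethyl}-6-[(3E)-5-{[(2E)-3-(4-(tert-butyldimethylsilyloxy)phenyl)prop-2-enoyl]oxy}-4-methylpent-3-en-1-yl]-2,3,4,7-tetrahydrooxepine-2-carboxylate | C[Si](C)(C)CCOC(=O)[C@@]1(CC(=O)c2cc(O[Si](C)(C)C(C)(C)C)ccc2O[Si](C)(C)C(C)(C)C)CCC=C(CC/C=C(\C)COC(=O)/C=C/c2ccc(O[Si](C)(C)C(C)(C)C)cc2)CO1
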